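**Retrosynthetic overview**
1. Target ⇐ desilylation ⇐ 2β,3β-oxirane by 1β-OH-directed epoxidation of a 1β-hydroxy-2-ene, which comes from a 3-oxo-1-ene by β-face epoxidation and Wharton transposition.
2. Ring A ⇐ intramolecular aldol of the 19,10-lactone enolate onto a Z-enal (C3–C4); lactone ⇐ intramolecular Michael addition of a 10α-propanoate onto a C5=C6 enoate (C4–C5); C1–C3 ⇐ acetylide addition to the C10 ketone.
3. Ring D ⇐ SmI2 ketyl–alkyne cyclization (C13–C16).
4. Ring B and the C8 quaternary centre ⇐ new dynamic kinetic enantioselective enamine Michael cyclization (C6–C8).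
5. Ring C ⇐ 3-ethoxycyclohex-2-enone (α'-aldol, Stork–Danheiser propargylation). Ring order: C, B, D, lactone, A, oxirane.

Assumption: gibberellane numbering and α/β descriptors are used for all intermediates (β = the face of H-9 and of the C15–C16 bridge), and the enantiomer of the catalyst that gives the series drawn is used in step 4.

**Route**

Step 1
Reactants: 1 3-ethoxycyclohex-2-en-1-one; 2 4-[(tert-butyldimethylsilyl)oxy]butanal
Product: 3 3-ethoxy-6-{1-hydroxy-4-[(tert-butyldimethylsilyl)oxy]butyl}cyclohex-2-en-1-one (racemic diastereomer mixture)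
Conditions: LiN(iPr)2 (1.1 equiv), THF, −78 °C; then 2, −78 °C; aq. NH4Cl
Reagents that add atoms: none
Why: Kinetic α'-deprotonation of the vinylogous ester and aldol addition to the aldehyde join C9 to C10; both new stereocentres are erased or equilibrated in steps 3 and 4, so no control is needed.

Step 2
Reactants: 3 3-ethoxy-6-{1-hydroxy-4-[(tert-butyldimethylsilyl)oxy]butyl}cyclohex-2-en-1-one
Product: 5 4-(1,4-dihydroxybutyl)-3-(prop-2-yn-1-yl)cyclohex-2-en-1-one, via Stork–Danheiser carbinol 4 (not isolated)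
Conditions: HC≡CCH2MgBr (3 equiv, freshly prepared in Et2O), Et2O–THF, −78 to 0 °C; then 2 M HCl, THF, 23 °C
Reagents that add atoms: propargylmagnesium bromide, C#CC[Mg]Br; water, O
Why: Stork–Danheiser transposition: 1,2-addition of the propargyl Grignard to the vinylogous ester carbonyl, then acid hydrolysis of the enol ether, dehydration to the transposed enone (C13=O, C14=C8) and loss of the silyl ether in the same acid treatment; no stereocentre of consequence is formed.

Step 3
Reactants: 5 4-(1,4-dihydroxybutyl)-3-(prop-2-yn-1-yl)cyclohex-2-en-1-one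
Product: 6 4-(4-oxobutanoyl)-3-(prop-2-yn-1-yl)cyclohex-2-en-1-one (racemic; C9 configurationally labile)
Conditions: (COCl)2, DMSO, CH2Cl2, −78 °C; then Et3N, −78 to 0 °C
Reagents that add atoms: none
Why: Swern oxidation activates both hydroxyls before base is added, so the 1,4-diol gives the keto-aldehyde and not a lactone; C9 becomes α to the C10 ketone and vinylogously α to the enone, hence freely epimerizing.

Step 4
Reactants: 6 4-(4-oxobutanoyl)-3-(prop-2-yn-1-yl)cyclohex-2-en-1-one
Product: 7 (1S,3aR,7aR)-3,6-dioxo-7a-(prop-2-yn-1-yl)octahydro-1H-indene-1-carbaldehyde (cis-fused; gibberellane C6 β-CHO; C8 β-propargyl; 9β-H)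
Conditions: 2-[diphenyl(trimethylsilyloxy)methyl]pyrrolidine (20 mol %, enantiomer giving 7), PhCO2H (20 mol %), toluene, 0 to 23 °C
Reagents that add atoms: none
Why: Proposed new method: a dynamic kinetic enantioselective intramolecular Michael addition in which the secondary amine turns the aldehyde into an E-enamine that adds 5-exo-trig to the β,β-disubstituted enone carbon C8 while C9 racemizes rapidly through its dienol, so both enantiomers of 6 drain through the lower of two diastereomeric transition states; the tether enforces the cis ring fusion (propargyl cis to H-9), the shielded enamine face fixes the absolute configuration of C8 and C9, C6 settles as the more stable epimer (irrelevant, it is planarized in step 9), and a secondary amine is chosen so that no pyrrole can form from the 1,4-keto-aldehyde; the closest known reaction type is the amine-catalysed enamine intramolecular Michael addition of formyl enones and its desymmetrizing variant on cyclohexadienones, neither shown to build a quaternary β-carbon under dynamic kinetic resolution.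

Step 5
Reactants: 7 (1S,3aR,7aR)-3,6-dioxo-7a-(prop-2-yn-1-yl)octahydro-1H-indene-1-carbaldehyde
Product: 8 (1S,3aR,7aS)-3,6-dioxo-7a-(prop-2-yn-1-yl)octahydro-1H-indene-1-carboxylic acid
Conditions: NaClO2, NaH2PO4, 2-methylbut-2-ene, t-BuOH–H2O, 0 °C
Reagents that add atoms: sodium chlorite, [Na+].[O-]Cl=O
Why: Pinnick oxidation converts the aldehyde to the C7 acid without touching ketones or the alkyne; the descriptor at C7a changes only because of ligand priorities.

Step 6
Reactants: 8 (1S,3aR,7aS)-3,6-dioxo-7a-(prop-2-yn-1-yl)octahydro-1H-indene-1-carboxylic acid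
Product: 9 2-(trimethylsilyl)ethyl (1S,3aR,7aS)-3,6-dioxo-7a-(prop-2-yn-1-yl)octahydro-1H-indene-1-carboxylate
Conditions: Me3SiCH2CH2OH, DCC, DMAP (cat.), CH2Cl2, 0 to 23 °C
Reagents that add atoms: 2-(trimethylsilyl)ethanol, C[Si](C)(C)CCO
Why: Steglich esterification installs a fluoride-labile ester that survives every base, acid, reductant and oxidant used later and is removed at the end without opening the oxirane.

Step 7
Reactants: 9 2-(trimethylsilyl)ethyl (1S,3aR,7aS)-3,6-dioxo-7a-(prop-2-yn-1-yl)octahydro-1H-indene-1-carboxylate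
Product: 10 tricyclic hydroxy ketone ester (rings B C D; 10-oxo; 13-hydroxy; 16-methylene; 6β-CO2CH2CH2SiMe3; 9β-H)
Conditions: SmI2 (2.5 equiv), (Me2N)3PO (10 equiv), t-BuOH (2.2 equiv), THF, −78 to 0 °C
Reagents that add atoms: none
Why: Samarium ketyl–alkyne 5-exo-dig radical cyclization joins C13 to C16 and leaves the exocyclic methylene and the bridgehead carbinol; ketyl formation is reversible and only the C13 ketyl has a low-strain closure (bicyclo[3.2.1]octane), whereas the C10 ketyl would have to form a norbornane; the C13 configuration is dictated by the bridge from C8.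

Step 8
Reactants: 10 tricyclic hydroxy ketone ester
Product: 11 13-O-triethylsilyl ether of 10
Conditions: Et3SiOTf, 2,6-lutidine, CH2Cl2, −78 to 0 °C
Reagents that add atoms: triethylsilyl trifluoromethanesulfonate, CC[Si](CC)(CC)OS(=O)(=O)C(F)(F)F
Why: Silylation of the tertiary carbinol is faster than enol silylation with the weak base lutidine; the ether prevents acylation in step 10 and hydroxyl-directed epoxidation of C16=C17 in step 18.

Step 9
Reactants: 11 13-O-triethylsilyl ether of 10
Product: 12 tricyclic enone ester (10-oxo-5-ene; 13-OSiEt3; C7 2-(trimethylsilyl)ethyl ester)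
Conditions: LiN(iPr)2 (1.1 equiv), THF, −78 °C; then PhS(Cl)=NtBu, −78 °C
Reagents that add atoms: none
Why: Mukaiyama one-pot dehydrogenation: the kinetic enolate forms at the C5 methylene (not at tertiary C9), is sulfenylated by N-tert-butylbenzenesulfinimidoyl chloride and eliminates toward C6 to give the C5=C6 enoate needed as Michael acceptor; C6 is planarized and C8, C9, C13 are untouched.

Step 10
Reactants: 12 tricyclic enone ester
Product: 14 10α-propanoyloxy-10β-(3,3-diethoxyprop-1-yn-1-yl) adduct of 12, via lithium alkoxide 13 (not isolated)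
Conditions: HC≡CCH(OEt)2, n-BuLi, THF, −78 °C; add 12, −78 °C; then (EtCO)2O, −78 to 0 °C; aq. NH4Cl
Reagents that add atoms: 3,3-diethoxyprop-1-yne, C#CC(OCC)OCC; propanoic anhydride, CCC(=O)OC(=O)CC
Why: 1,2-Addition of the lithium acetylide to the C10 ketone occurs from the β-face (syn to H-9, away from C11 and C14 on the α-face), which places O-10 α and C1 β, and the tertiary alkoxide is acylated in the same flask.

Step 11
Reactants: 14 10α-propanoyloxy-10β-(3,3-diethoxyprop-1-yn-1-yl) adduct
Product: 15 19,10-γ-lactone (C4 epimer mixture; 5β-H; 6β-ester; 10β-alkynyl acetal)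
Conditions: KN(SiMe3)2 (1.1 equiv), THF, −78 to 0 °C; then t-BuOH (5 equiv), 0 °C; AcOH
Reagents that add atoms: none
Why: Intramolecular 5-exo-trig Michael addition of the propanoate enolate to C5 of the enoate, as in the classical hydrofluorenone approach to gibberellins; the tether on the 10α-oxygen delivers C4 to the α-face of C5 (cis-fused lactone, H-5 β), the alkoxide-mediated equilibration sets C6 as the more stable 6β-ester (trans to C4), and the C4 mixture is erased in step 14.

Step 12
Reactants: 15 19,10-γ-lactone with 10β-alkynyl acetal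
Product: 16 19,10-γ-lactone with 10β-[(Z)-3,3-diethoxyprop-1-en-1-yl] group
Conditions: H2 (1 atm), Pd on CaCO3 poisoned with Pb(OAc)2, quinoline, EtOAc, 23 °C
Reagents that add atoms: none
Why: Lindlar semihydrogenation gives the Z-alkene by syn addition and leaves the 1,1-disubstituted C16=C17 alkene alone; no stereocentre is formed.

Step 13
Reactants: 16 19,10-γ-lactone with 10β-[(Z)-3,3-diethoxyprop-1-en-1-yl] group
Product: 17 19,10-γ-lactone with 10β-[(Z)-3-oxoprop-1-en-1-yl] group
Conditions: pyridinium p-toluenesulfonate (cat.), acetone–H2O (10:1), 23 °C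
Reagents that add atoms: water, O
Why: Mild hydrolysis of the allylic acetal frees the Z-enal without cleaving the tertiary silyl ether or the silylethyl ester; used at once to avoid Z to E isomerization.

Step 14
Reactants: 17 19,10-γ-lactone with 10β-[(Z)-3-oxoprop-1-en-1-yl] group
Product: 18 2-(trimethylsilyl)ethyl 13-O-triethylsilylgibberellate (3β-OH) together with its 3-epimer
Conditions: LiN(SiMe3)2 (1.2 equiv), THF, −78 to −40 °C; aq. NH4Cl
Reagents that add atoms: none
Why: Intramolecular aldol addition of the lactone enolate (C4) to the enal carbonyl (C3) closes ring A; only the enolate face syn to the C10–C1 arm can reach the aldehyde, so C4 is fixed (18-methyl β, lactone α), the lactone α-hydrogen is more acidic and less hindered than H-6, and the C3 carbinol mixture is erased in step 15.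

Step 15
Reactants: 18 3-hydroxy-1-ene lactone (3-epimer mixture)
Product: 19 3-oxo-1-ene lactone (13-OSiEt3; C7 2-(trimethylsilyl)ethyl ester)
Conditions: Dess–Martin periodinane, CH2Cl2, 0 to 23 °C
Reagents that add atoms: none
Why: Oxidation of the allylic alcohol converges both C3 epimers on one enone; C4 is quaternary, so nothing can epimerize.

Step 16
Reactants: 19 3-oxo-1-ene lactone
Product: 20 1β,2β-epoxy-3-oxo lactone
Conditions: t-BuOOH (2 equiv), DBU (0.5 equiv), CH2Cl2, 0 °C
Reagents that add atoms: tert-butyl hydroperoxide, CC(C)(C)OO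
Why: Weitz–Scheffer nucleophilic epoxidation; the peroxide anion adds to C1 from the β-face because the lactone bridge covers the α-face of ring A, and anhydrous conditions with a non-nucleophilic base avoid retro-Claisen opening of the β-keto lactone.

Step 17
Reactants: 20 1β,2β-epoxy-3-oxo lactone
Product: 22 1β-hydroxy-2-ene lactone (13-OSiEt3; C7 2-(trimethylsilyl)ethyl ester), via epoxy hydrazone 21 (not isolated)
Conditions: N2H4·H2O (3 equiv), AcOH (cat.), MeOH, 0 to 23 °C
Reagents that add atoms: none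
Why: Wharton transposition: the hydrazone opens the oxirane and loses N2, giving the C2=C3 alkene and the C1 carbinol with the C1–O bond untouched, so the 1β configuration comes straight from the epoxide.

Step 18
Reactants: 22 1β-hydroxy-2-ene lactone
Product: 23 bis-silyl-protected target (13-O-triethylsilyl ether and C7 2-(trimethylsilyl)ethyl ester of the 1β-hydroxy-2β,3β-epoxy lactone)
Conditions: VO(acac)2 (5 mol %), t-BuOOH (1.5 equiv), CH2Cl2, 0 to 23 °C
Reagents that add atoms: tert-butyl hydroperoxide, CC(C)(C)OO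
Why: Vanadium-catalysed hydroxyl-directed epoxidation delivers oxygen syn to the 1β-hydroxyl (also the open face), giving the 2β,3β-oxirane; C16=C17 is not touched because O-13 is silylated.

Step 19
Reactants: 23 bis-silyl-protected target
Product: 24 target gibberellin (2β,3β-epoxy-1β,13-dihydroxy-20-norgibberell-16-ene-7,19-dioic acid 19,10-lactone)
Conditions: Bu4NF (4 equiv), AcOH (2 equiv), THF, 0 to 23 °C; aq. NH4Cl, then dilute HCl to pH 3
Reagents that add atoms: none
Why: Fluoride removes the silyl ether and fragments the silylethyl ester in one operation; the hydroxyl and oxirane are cis, so no Payne rearrangement is possible, and no stereocentre is affected.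

**Compound list**
1 | 3-ethoxycyclohex-2-en-1-one | CCOC1=CC(=O)CCC1 | starting material
2 | 4-[(tert-butyldimethylsilyl)oxy]butanal | O=CCCCO[Si](C)(C)C(C)(C)C | starting material
3 | 3-ethoxy-6-{1-hydroxy-4-[(tert-butyldimethylsilyl)oxy]butyl}cyclohex-2-en-1-one (racemic, both diastereomers; centres erased later) | CCOC1=CC(=O)C(CC1)C(O)CCCO[Si](C)(C)C(C)(C)C | intermediate
4 | 3-ethoxy-6-{1-hydroxy-4-[(tert-butyldimethylsilyl)oxy]butyl}-1-(prop-2-yn-1-yl)cyclohex-2-en-1-ol (stereoisomer mixture, not isolated) | CCOC1=CC(O)(CC#C)C(CC1)C(O)CCCO[Si](C)(C)C(C)(C)C | intermediate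
5 | 4-(1,4-dihydroxybutyl)-3-(prop-2-yn-1-yl)cyclohex-2-en-1-one (racemic, both diastereomers) | C#CCC1=CC(=O)CCC1C(O)CCCO | intermediate
6 | 4-(4-oxobutanoyl)-3-(prop-2-yn-1-yl)cyclohex-2-en-1-one (racemic, labile at C9) | C#CCC1=CC(=O)CCC1C(=O)CCC=O | intermediate
7 | (1S,3aR,7aR)-3,6-dioxo-7a-(prop-2-yn-1-yl)octahydro-1H-indene-1-carbaldehyde | C#CC[C@]12CC(=O)CC[C@H]1C(=O)C[C@@H]2C=O | intermediate
8 | (1S,3aR,7aS)-3,6-dioxo-7a-(prop-2-yn-1-yl)octahydro-1H-indene-1-carboxylic acid | C#CC[C@]12CC(=O)CC[C@H]1C(=O)C[C@@H]2C(=O)O | intermediate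
9 | 2-(trimethylsilyl)ethyl (1S,3aR,7aS)-3,6-dioxo-7a-(prop-2-yn-1-yl)octahydro-1H-indene-1-carboxylate | C#CC[C@]12CC(=O)CC[C@H]1C(=O)C[C@@H]2C(=O)OCC[Si](C)(C)C | intermediate
10 | tricyclic hydroxy ketone ester (rings B, C, D; 10-oxo, 13-hydroxy, 16-methylene, 6β-ester, 9β-H) | C=C1C[C@]23C[C@@]1(O)CC[C@H]2C(=O)C[C@@H]3C(=O)OCC[Si](C)(C)C | intermediate
11 | 13-O-triethylsilyl ether of 10 | C=C1C[C@]23C[C@@]1(O[Si](CC)(CC)CC)CC[C@H]2C(=O)C[C@@H]3C(=O)OCC[Si](C)(C)C | intermediate
12 | tricyclic enone ester (10-oxo-5-ene, 13-OSiEt3) | C=C1C[C@]23C[C@@]1(O[Si](CC)(CC)CC)CC[C@H]2C(=O)C=C3C(=O)OCC[Si](C)(C)C | intermediate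
13 | lithium 10α-alkoxide of the 10β-(3,3-diethoxyprop-1-yn-1-yl) adduct (not isolated) | C=C1C[C@]23C[C@@]1(O[Si](CC)(CC)CC)CC[C@H]2[C@@](C#CC(OCC)OCC)([O-])C=C3C(=O)OCC[Si](C)(C)C.[Li+] | intermediate
14 | 10α-propanoyloxy-10β-(3,3-diethoxyprop-1-yn-1-yl) adduct | C=C1C[C@]23C[C@@]1(O[Si](CC)(CC)CC)CC[C@H]2[C@@](C#CC(OCC)OCC)(OC(=O)CC)C=C3C(=O)OCC[Si](C)(C)C | intermediate
15 | 19,10-γ-lactone with 10β-(3,3-diethoxyprop-1-yn-1-yl) group (C4 epimers; 5β-H, 6β-ester) | C=C1C[C@]23C[C@@]1(O[Si](CC)(CC)CC)CC[C@H]2[C@@]2(C#CC(OCC)OCC)OC(=O)C(C)[C@H]2[C@@H]3C(=O)OCC[Si](C)(C)C | intermediate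
16 | 19,10-γ-lactone with 10β-[(Z)-3,3-diethoxyprop-1-en-1-yl] group (C4 epimers) | C=C1C[C@]23C[C@@]1(O[Si](CC)(CC)CC)CC[C@H]2[C@@]2(/C=C\C(OCC)OCC)OC(=O)C(C)[C@H]2[C@@H]3C(=O)OCC[Si](C)(C)C | intermediate
17 | 19,10-γ-lactone with 10β-[(Z)-3-oxoprop-1-en-1-yl] group (C4 epimers) | C=C1C[C@]23C[C@@]1(O[Si](CC)(CC)CC)CC[C@H]2[C@@]2(/C=C\C=O)OC(=O)C(C)[C@H]2[C@@H]3C(=O)OCC[Si](C)(C)C | intermediate
18 | 2-(trimethylsilyl)ethyl 13-O-triethylsilylgibberellate and its 3-epimer (3-hydroxy-1-ene) | C=C1C[C@]23C[C@@]1(O[Si](CC)(CC)CC)CC[C@H]2[C@@]12C=CC(O)[C@@](C)(C(=O)O1)[C@H]2[C@@H]3C(=O)OCC[Si](C)(C)C | intermediate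
19 | 3-oxo-1-ene lactone | C=C1C[C@]23C[C@@]1(O[Si](CC)(CC)CC)CC[C@H]2[C@@]12C=CC(=O)[C@@](C)(C(=O)O1)[C@H]2[C@@H]3C(=O)OCC[Si](C)(C)C | intermediate
20 | 1β,2β-epoxy-3-oxo lactone | C=C1C[C@]23C[C@@]1(O[Si](CC)(CC)CC)CC[C@H]2[C@@]12[C@@H]4O[C@@H]4C(=O)[C@@](C)(C(=O)O1)[C@H]2[C@@H]3C(=O)OCC[Si](C)(C)C | intermediate
21 | hydrazone of 20 (not isolated) | C=C1C[C@]23C[C@@]1(O[Si](CC)(CC)CC)CC[C@H]2[C@@]12[C@@H]4O[C@@H]4C(=NN)[C@@](C)(C(=O)O1)[C@H]2[C@@H]3C(=O)OCC[Si](C)(C)C | intermediate
22 | 1β-hydroxy-2-ene lactone | C=C1C[C@]23C[C@@]1(O[Si](CC)(CC)CC)CC[C@H]2[C@@]12[C@H](O)C=C[C@@](C)(C(=O)O1)[C@H]2[C@@H]3C(=O)OCC[Si](C)(C)C | intermediate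
23 | bis-silyl-protected target (13-O-triethylsilyl ether and C7 2-(trimethylsilyl)ethyl ester of the 1β-hydroxy-2β,3β-epoxy lactone) | C=C1C[C@]23C[C@@]1(O[Si](CC)(CC)CC)CC[C@H]2[C@@]12[C@H](O)[C@@H]4O[C@@H]4[C@@](C)(C(=O)O1)[C@H]2[C@@H]3C(=O)OCC[Si](C)(C)C | intermediate
24 | target gibberellin (2β,3β-epoxy-1β,13-dihydroxy-20-norgibberell-16-ene-7,19-dioic acid 19,10-lactone) | C=C1C[C@]23C[C@@]1(O)CC[C@H]2[C@@]12OC(=O)[C@@](C)([C@H]1[C@@H]3C(=O)O)[C@H]1O[C@H]1[C@H]2O | target

**Totals**
Total steps: 19. Longest linear sequence: 19 (fully linear from 1 and 2).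

**Steps most likely to fail**

Step 4 (the proposed new cyclization). The enamine may be too weak for the β,β-disubstituted enone, or the dynamic resolution may give low enantiomeric excess. The fallback uses only known chemistry, sets out from 6 and comes back at 8. Ketone-aldehyde 6 is condensed with stoichiometric pyrrolidine (AcOH, MeCN, 40 °C) to the pyrrolidine enamine F1. F1 closes ring B by a Stork enamine intramolecular Michael addition, and aqueous acetic acid releases the racemic cis-fused keto-aldehyde F2. Pinnick oxidation gives the racemic acid F3. Salt formation with 1-phenylethanamine (the enantiomer that precipitates 8) and fractional crystallization should give the less soluble 1-phenylethylammonium salt F4 of the wanted acid, while the salt of the antipode F5 stays in the mother liquor. Dilute HCl liberates 8.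

Step 7 (chemoselectivity of the ketyl cyclization). The C10 ketone may be reduced or may itself cyclize. The fallback replaces the radical by a polar organochromium addition, sets out from 9 and comes back at 10. Markovnikov hydroiodination of the terminal alkyne (Me3SiCl, NaI, H2O, MeCN) gives the 2-iodoallyl diketone F6. An intramolecular Nozaki–Hiyama–Kishi reaction (CrCl2, NiCl2 cat., DMF) then adds the alkenylchromium to the less hindered C13 ketone, whose product-like transition state disfavours the strained norbornane alternative at C10.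

Step 17 (Wharton transposition). Hydrazine may attack the lactone, or the yield may be low. The fallback sets out from 20 and comes back at 22. Luche reduction (NaBH4, CeCl3·7H2O, MeOH) gives the 1β,2β-epoxy-3-ol F7, either C3 epimer being usable. 1,1'-Thiocarbonyldiimidazole converts it into the imidazole-1-carbothioate F8. Bu3SnH with AIBN (toluene, 80 °C) generates the C3 radical, which opens the adjacent oxirane to the C2=C3 alkene and the 1β-oxygen radical, reduced to 22.

Further compounds
F1 | step 4 | pyrrolidine enamine of 6 | C#CCC1=CC(=O)CCC1C(=O)C/C=C/N1CCCC1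
F2 | step 4 | racemic cis-fused keto-aldehyde (racemate of 7, one enantiomer drawn) | C#CC[C@]12CC(=O)CC[C@H]1C(=O)C[C@@H]2C=O
F3 | step 4 | racemic acid (racemate of 8, one enantiomer drawn) | C#CC[C@]12CC(=O)CC[C@H]1C(=O)C[C@@H]2C(=O)O
F4 | step 4 | 1-phenylethylammonium salt of 8 (hand of the amine not drawn here or in F5) | CC([NH3+])c1ccccc1.C#CC[C@]12CC(=O)CC[C@H]1C(=O)C[C@@H]2C(=O)[O-]
F5 | step 4 | 1-phenylethylammonium salt of the antipode of 8 | CC([NH3+])c1ccccc1.C#CC[C@@]12CC(=O)CC[C@@H]1C(=O)C[C@H]2C(=O)[O-]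
F6 | step 7 | 2-iodoallyl analogue of 9 | C=C(I)C[C@]12CC(=O)CC[C@H]1C(=O)C[C@@H]2C(=O)OCC[Si](C)(C)C
F7 | step 17 | 1β,2β-epoxy-3-hydroxy lactone (C3 epimers) | C=C1C[C@]23C[C@@]1(O[Si](CC)(CC)CC)CC[C@H]2[C@@]12[C@@H]4O[C@@H]4C(O)[C@@](C)(C(=O)O1)[C@H]2[C@@H]3C(=O)OCC[Si](C)(C)C
F8 | step 17 | 3-O-(imidazol-1-ylcarbonothioyl) derivative of F7 | C=C1C[C@]23C[C@@]1(O[Si](CC)(CC)CC)CC[C@H]2[C@@]12[C@@H]4O[C@@H]4C(OC(=S)n5ccnc5)[C@@](C)(C(=O)O1)[C@H]2[C@@H]3C(=O)OCC[Si](C)(C)C
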